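**Retrosynthetic overview**

- Target 19 comes from 18 by removal of four MOM ethers.
- The strategy rests on the α-hydroxy ketone C3(OH)–C4(=O) of ring C, with O1 already joining C8a of ring A to C2. Ring C is closed last, at C3–C4, by a carbene-catalysed crossed benzoin of dialdehyde 17 with dynamic kinetic resolution at the labile C2.
- 17 comes from the O1–C2 ether bond (phenoxide of ring A aldehyde 9 on the ring B α-bromo ester 14), then reduction to the diol and double oxidation.
- 9 comes from 2-methoxyresorcinol: C–H borylation/oxidation (C8a oxygen), Claisen rearrangement (C8 prenyl), ortho-formylation (C4). 14 comes from homogentisic acid.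
- Rings A and B are bought; ring C is the only ring formed.

Key step: step 13

Assumption: whichever antipode of the triazolium salt delivers the 2R series is taken; the sense of induction cannot be predicted for this substrate class, and a test run shows which of the two to use.

**Route**

Step 1
Reactants: 1 2-methoxyresorcinol (2-methoxybenzene-1,3-diol)
Product: 2 2-methoxy-1,3-bis(methoxymethoxy)benzene
Conditions: MOMCl, i-Pr2NEt, CH2Cl2, 0 °C to rt
Reagents that add atoms: chloromethyl methyl ether (MOMCl), COCCl
Why: O-alkylation of both phenols with the chloromethyl ether under amine base (Williamson-type acetal formation) should give the bis-MOM ether, which is stable to the borylation, rearrangement, hydride and enolate conditions that follow.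

Step 2
Reactants: 2 2-methoxy-1,3-bis(methoxymethoxy)benzene
Product: 3 2-[4-methoxy-3,5-bis(methoxymethoxy)phenyl]-4,4,5,5-tetramethyl-1,3,2-dioxaborolane
Conditions: B2pin2, [Ir(OMe)(cod)]2 (cat.), 4,4'-di-tert-butyl-2,2'-bipyridine, THF, 80 °C
Reagents that add atoms: bis(pinacolato)diboron, CC1(C)OB(OC1(C)C)B1OC(C)(C)C(C)(C)O1
Why: iridium-catalysed aromatic C–H borylation is governed by sterics and should go to C5, the only ring position without an ortho substituent.

Step 3
Reactants: 3 2-[4-methoxy-3,5-bis(methoxymethoxy)phenyl]-4,4,5,5-tetramethyl-1,3,2-dioxaborolane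
Product: 4 4-methoxy-3,5-bis(methoxymethoxy)phenol
Conditions: 30% aq. H2O2, NaOH, THF, 0 °C to rt
Reagents that add atoms: hydrogen peroxide, OO
Why: oxidation of the aryl boronate with alkaline peroxide (boron-to-oxygen 1,2-shift, then hydrolysis) should give the phenol without touching the base-stable MOM ethers.

Step 4
Reactants: 4 4-methoxy-3,5-bis(methoxymethoxy)phenol; 5 3-chloro-3-methylbut-1-yne
Product: 6 2-methoxy-1,3-bis(methoxymethoxy)-5-[(2-methylbut-3-yn-2-yl)oxy]benzene
Conditions: DBU, CuCl2 (cat.), MeCN, 0 °C
Reagents that add atoms: none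
Why: copper-catalysed O-propargylation of a phenol with a tertiary propargylic chloride is the standard entry to 1,1-dimethylpropargyl aryl ethers, and this phenol has no ortho substituent to hinder it.

Step 5
Reactants: 6 2-methoxy-1,3-bis(methoxymethoxy)-5-[(2-methylbut-3-yn-2-yl)oxy]benzene
Product: 8 4-methoxy-3,5-bis(methoxymethoxy)-2-(3-methylbut-2-en-1-yl)phenol, via 1,1-dimethylallyl aryl ether 7 (not isolated)
Conditions: H2 (1 atm), Pd/CaCO3 poisoned with Pb(OAc)2, quinoline, EtOAc, rt; filter; then PhMe, 110 °C
Reagents that add atoms: none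
Why: Lindlar semi-hydrogenation should give the reverse-prenyl ether 7, whose aromatic Claisen rearrangement carries the allyl unit to the ortho carbon with allylic transposition, so a linear prenyl group results; the two ortho positions are equivalent and the para position is blocked by the methoxy group.

Step 6
Reactants: 8 4-methoxy-3,5-bis(methoxymethoxy)-2-(3-methylbut-2-en-1-yl)phenol
Product: 9 2-hydroxy-5-methoxy-4,6-bis(methoxymethoxy)-3-(3-methylbut-2-en-1-yl)benzaldehyde
Conditions: MgCl2, Et3N, (CH2O)n, MeCN, reflux
Reagents that add atoms: paraformaldehyde (as formaldehyde), C=O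
Why: in the Casnati–Skattebøl ortho-formylation the magnesium phenoxide delivers formaldehyde to the only free ortho position and a second formaldehyde oxidises the hydroxymethyl intermediate by hydride transfer, under conditions that acetals and the prenyl group tolerate.

Step 7
Reactants: 10 homogentisic acid (2,5-dihydroxyphenylacetic acid)
Product: 11 methyl 2-(2,5-dihydroxyphenyl)acetate
Conditions: MeOH, H2SO4 (cat.), reflux, N2
Reagents that add atoms: methanol, CO
Why: Fischer esterification in a large excess of methanol should give the methyl ester and keeps the acid from closing to the lactone.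

Step 8
Reactants: 11 methyl 2-(2,5-dihydroxyphenyl)acetate
Product: 12 methyl 2-[2,5-bis(methoxymethoxy)phenyl]acetate
Conditions: MOMCl, i-Pr2NEt, CH2Cl2, 0 °C to rt
Reagents that add atoms: chloromethyl methyl ether (MOMCl), COCCl
Why: MOM protection of both phenols under amine base (Williamson-type acetal formation) should outrun lactonisation of the ortho-hydroxy ester and gives the same protecting group as on ring A.

Step 9
Reactants: 12 methyl 2-[2,5-bis(methoxymethoxy)phenyl]acetate
Product: 14 methyl 2-bromo-2-[2,5-bis(methoxymethoxy)phenyl]acetate (racemic), via lithium ester enolate 13 (not isolated)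
Conditions: LiN(SiMe3)2, THF, −78 °C; then cannulate into NBS, THF, −78 °C; aqueous work-up
Reagents that add atoms: N-bromosuccinimide, O=C1CCC(=O)N1Br
Why: electrophilic bromination of the preformed ester enolate, with inverse addition at low temperature, should put bromine on the α-carbon and not on the electron-rich ring; the new centre is left racemic because it becomes the labile C2.

Step 10
Reactants: 9 2-hydroxy-5-methoxy-4,6-bis(methoxymethoxy)-3-(3-methylbut-2-en-1-yl)benzaldehyde; 14 methyl 2-bromo-2-[2,5-bis(methoxymethoxy)phenyl]acetate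
Product: 15 methyl 2-[2,5-bis(methoxymethoxy)phenyl]-2-[2-formyl-4-methoxy-3,5-bis(methoxymethoxy)-6-(3-methylbut-2-en-1-yl)phenoxy]acetate (racemic)
Conditions: K2CO3, DMF, rt
Reagents that add atoms: none
Why: Williamson ether synthesis (SN2) of the phenoxide on a benzylic α-bromo ester, a strongly activated electrophile without β-hydrogens, should form the O1–C2 bond at room temperature, where the product does not yet close by aldol addition onto the formyl group.

Step 11
Reactants: 15 methyl 2-[2,5-bis(methoxymethoxy)phenyl]-2-[2-formyl-4-methoxy-3,5-bis(methoxymethoxy)-6-(3-methylbut-2-en-1-yl)phenoxy]acetate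
Product: 16 2-[2,5-bis(methoxymethoxy)phenyl]-2-[2-(hydroxymethyl)-4-methoxy-3,5-bis(methoxymethoxy)-6-(3-methylbut-2-en-1-yl)phenoxy]ethan-1-ol (racemic)
Conditions: LiAlH4, THF, 0 °C; then H2O, aq. NaOH
Reagents that add atoms: none
Why: hydride reduction with LiAlH4 should take both the aryl aldehyde and the ester to primary alcohols and leaves ethers, acetals and the trisubstituted alkene alone.

Step 12
Reactants: 16 2-[2,5-bis(methoxymethoxy)phenyl]-2-[2-(hydroxymethyl)-4-methoxy-3,5-bis(methoxymethoxy)-6-(3-methylbut-2-en-1-yl)phenoxy]ethan-1-ol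
Product: 17 2-[2,5-bis(methoxymethoxy)phenyl]-2-[2-formyl-4-methoxy-3,5-bis(methoxymethoxy)-6-(3-methylbut-2-en-1-yl)phenoxy]acetaldehyde (racemic, C2 labile; used crude)
Conditions: Dess–Martin periodinane, pyridine, CH2Cl2, 0 °C, Ar; quick aq. Na2S2O3/NaHCO3 wash
Reagents that add atoms: none
Why: Dess–Martin oxidation should convert both primary alcohols into aldehydes under buffered, non-aqueous conditions that stop at the aldehyde stage, and the crude dialdehyde is carried on at once because its α-aryloxy-α-aryl aldehyde enolises easily.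

Step 13
Reactants: 17 2-[2,5-bis(methoxymethoxy)phenyl]-2-[2-formyl-4-methoxy-3,5-bis(methoxymethoxy)-6-(3-methylbut-2-en-1-yl)phenoxy]acetaldehyde
Product: 18 (2R,3R)-2-[2,5-bis(methoxymethoxy)phenyl]-3-hydroxy-6-methoxy-5,7-bis(methoxymethoxy)-8-(3-methylbut-2-en-1-yl)-2,3-dihydro-4H-chromen-4-one
Conditions: cis-2-(pentafluorophenyl)-5a,10b-dihydro-4H,6H-indeno[2,1-b][1,2,4]triazolo[4,3-d][1,4]oxazin-2-ium tetrafluoroborate (15 mol%, enantiomer that gives the required 2R configuration in 18), i-Pr2NEt (30 mol%), PhMe, 4 Å MS, 0 °C, Ar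
Reagents that add atoms: none
Why: Proposed new method: the triazolylidene released by the amine adds to the ring A formyl group (C4), proton transfer gives the Breslow intermediate, and this acyl anion equivalent attacks the tethered aldehyde carbon C3 in a 6-exo-trig closure of ring C, after which loss of the carbene leaves the C4 ketone and the C3 carbinol. The closest known reactions are the carbene-catalysed intramolecular crossed benzoin closures of 2-(2-oxoalkoxy)benzaldehydes to 3-hydroxychroman-4-ones and the carbene-catalysed dynamic kinetic resolutions of base-labile α-substituted carbonyl compounds, neither of which has been shown on a dialdehyde whose α-aryloxy-α-aryl centre racemises during the closure. C2 is set by the catalyst: its hydrogen is α to a formyl, an aryl and an aryloxy group, so the amine should racemise 17 through the enol faster than the hindered, electron-rich aryl aldehyde is converted, and the indane wall of the catalyst is expected to let only the 2R enantiomer reach the Breslow carbon with its aryl group pseudo-equatorial. C3 is set in the same transition state anti to the C2 aryl group, and any cis isomer should drift to the diequatorial trans isomer by amine-mediated enolisation of the C3 hydrogen next to the new ketone, a process that leaves C2 alone. The closure itself has to stay irreversible (0 °C, weak base, work-up at full conversion), since a retro-benzoin would return product to the racemising dialdehyde and wear down the enantiomeric purity. The step needs acyl anion formation at the aryl aldehyde and not at the aliphatic one, whose Breslow intermediate could expel the aryloxide; the benzylic stabilisation of the aryl-derived intermediate, the fully substituted carbon next to the aliphatic formyl group and the small, electron-poor N-pentafluorophenyl carbene are what should secure it.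

Step 14
Reactants: 18 (2R,3R)-2-[2,5-bis(methoxymethoxy)phenyl]-3-hydroxy-6-methoxy-5,7-bis(methoxymethoxy)-8-(3-methylbut-2-en-1-yl)-2,3-dihydro-4H-chromen-4-one
Product: 19 (2R,3R)-2-(2,5-dihydroxyphenyl)-3,5,7-trihydroxy-6-methoxy-8-(3-methylbut-2-en-1-yl)-2,3-dihydro-4H-chromen-4-one
Conditions: 3 M aq. HCl, degassed MeOH, 45 °C, Ar; stop as soon as the last MOM ether is gone
Reagents that add atoms: none
Why: acid-catalysed acetal solvolysis (transacetalisation to methanol) should free all five phenols under conditions short and mild enough to spare the prenyl group and the thermodynamically preferred trans C2/C3 arrangement, and the inert atmosphere protects the hydroquinone ring.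

**Compound list**

1 | 2-methoxyresorcinol | COc1c(O)cccc1O | starting material
2 | 2-methoxy-1,3-bis(methoxymethoxy)benzene | COCOc1cccc(OCOC)c1OC | intermediate
3 | 2-[4-methoxy-3,5-bis(methoxymethoxy)phenyl]-4,4,5,5-tetramethyl-1,3,2-dioxaborolane | COCOc1cc(cc(OCOC)c1OC)B1OC(C)(C)C(C)(C)O1 | intermediate
4 | 4-methoxy-3,5-bis(methoxymethoxy)phenol | COCOc1cc(O)cc(OCOC)c1OC | intermediate
5 | 3-chloro-3-methylbut-1-yne | CC(C)(Cl)C#C | starting material
6 | 2-methoxy-1,3-bis(methoxymethoxy)-5-[(2-methylbut-3-yn-2-yl)oxy]benzene | COCOc1cc(OC(C)(C)C#C)cc(OCOC)c1OC | intermediate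
7 | 2-methoxy-1,3-bis(methoxymethoxy)-5-[(2-methylbut-3-en-2-yl)oxy]benzene (not isolated) | COCOc1cc(OC(C)(C)C=C)cc(OCOC)c1OC | intermediate
8 | 4-methoxy-3,5-bis(methoxymethoxy)-2-(3-methylbut-2-en-1-yl)phenol | COCOc1cc(O)c(CC=C(C)C)c(OCOC)c1OC | intermediate
9 | 2-hydroxy-5-methoxy-4,6-bis(methoxymethoxy)-3-(3-methylbut-2-en-1-yl)benzaldehyde | COCOc1c(C=O)c(O)c(CC=C(C)C)c(OCOC)c1OC | intermediate
10 | homogentisic acid | O=C(O)Cc1cc(O)ccc1O | starting material
11 | methyl 2-(2,5-dihydroxyphenyl)acetate | COC(=O)Cc1cc(O)ccc1O | intermediate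
12 | methyl 2-[2,5-bis(methoxymethoxy)phenyl]acetate | COCOc1ccc(OCOC)c(CC(=O)OC)c1 | intermediate
13 | lithium enolate of 12 (not isolated) | [Li+].COCOc1ccc(OCOC)c(C=C([O-])OC)c1 | intermediate
14 | methyl 2-bromo-2-[2,5-bis(methoxymethoxy)phenyl]acetate (racemic) | COCOc1ccc(OCOC)c(C(Br)C(=O)OC)c1 | intermediate
15 | methyl 2-[2,5-bis(methoxymethoxy)phenyl]-2-[2-formyl-4-methoxy-3,5-bis(methoxymethoxy)-6-(3-methylbut-2-en-1-yl)phenoxy]acetate (racemic) | COC(=O)C(Oc1c(C=O)c(OCOC)c(OC)c(OCOC)c1CC=C(C)C)c1cc(OCOC)ccc1OCOC | intermediate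
16 | 2-[2,5-bis(methoxymethoxy)phenyl]-2-[2-(hydroxymethyl)-4-methoxy-3,5-bis(methoxymethoxy)-6-(3-methylbut-2-en-1-yl)phenoxy]ethan-1-ol (racemic) | OCC(Oc1c(CO)c(OCOC)c(OC)c(OCOC)c1CC=C(C)C)c1cc(OCOC)ccc1OCOC | intermediate
17 | 2-[2,5-bis(methoxymethoxy)phenyl]-2-[2-formyl-4-methoxy-3,5-bis(methoxymethoxy)-6-(3-methylbut-2-en-1-yl)phenoxy]acetaldehyde (racemic) | O=CC(Oc1c(C=O)c(OCOC)c(OC)c(OCOC)c1CC=C(C)C)c1cc(OCOC)ccc1OCOC | intermediate
18 | (2R,3R)-2-[2,5-bis(methoxymethoxy)phenyl]-3-hydroxy-6-methoxy-5,7-bis(methoxymethoxy)-8-(3-methylbut-2-en-1-yl)-2,3-dihydro-4H-chromen-4-one | COc1c(OCOC)c(CC=C(C)C)c2c(c1OCOC)C(=O)[C@H](O)[C@@H](c1cc(OCOC)ccc1OCOC)O2 | intermediate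
19 | (2R,3R)-2-(2,5-dihydroxyphenyl)-3,5,7-trihydroxy-6-methoxy-8-(3-methylbut-2-en-1-yl)-2,3-dihydro-4H-chromen-4-one | COc1c(O)c(CC=C(C)C)c2c(c1O)C(=O)[C@H](O)[C@@H](c1cc(O)ccc1O)O2 | target

**Step count**

Total: 14 steps. Longest linear sequence: 11 steps (steps 1–6 and 10–14, from 2-methoxyresorcinol).

**Steps most likely to fail**

Step 13 (carries the label). Three processes can defeat it:
- Acyl anion formation at the aliphatic aldehyde, followed by expulsion of the ring A aryloxide and an internal redox to an aryl ester.
- Ring closure of the mismatched C2 enantiomer at a competitive rate, or retro-benzoin, either of which lowers the enantiomeric purity.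
- Amine-induced aldol closure of the C2 enol onto the aryl aldehyde, or β-elimination of O1 from the product enolate.

The fallback uses known chemistry, sets out from 9 and returns at 18. O-Allylation of 9 (allyl bromide, K2CO3, DMF) gives 2-(allyloxy)-5-methoxy-4,6-bis(methoxymethoxy)-3-(3-methylbut-2-en-1-yl)benzaldehyde F1. Addition of MeMgBr gives 1-[2-(allyloxy)-5-methoxy-4,6-bis(methoxymethoxy)-3-(3-methylbut-2-en-1-yl)phenyl]ethan-1-ol F2, and Dess–Martin oxidation gives the corresponding acetophenone F3. Claisen–Schmidt condensation (KOH, EtOH) with 2,5-bis(methoxymethoxy)benzaldehyde F4, made from commercial 2,5-dihydroxybenzaldehyde with MOMCl and i-Pr2NEt, gives the (E)-chalcone F5. Juliá–Colonna epoxidation (poly-L-leucine, urea–H2O2, DBU, THF) sets both stereocentres in the (αR,βS)-epoxide F6; poly-D-leucine is at hand if the sense is reversed. Pd(PPh3)4 and morpholine remove the allyl group to give the 2'-hydroxy epoxide F7. Catalytic camphorsulfonic acid (CH2Cl2, 0 °C) then lets the free phenol open the epoxide at the benzylic carbon with inversion, which closes ring C as the trans (2R,3R) compound 18. Only the oxygen destined to be O1 is free at that point, so the regiochemistry of ring closure is fixed.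

Step 12. The doubly activated dialdehyde may decompose during the simultaneous oxidation and work-up, by enolisation followed by aldol closure onto the aryl aldehyde or by air oxidation of the enol, and the crude material cannot be purified. The fallback sets out from 16 and returns at 17, and introduces the two carbonyl groups in separate operations. MnO2 (CH2Cl2, rt) oxidises only the benzylic alcohol and gives the stable, purifiable 2-{1-[2,5-bis(methoxymethoxy)phenyl]-2-hydroxyethoxy}-5-methoxy-4,6-bis(methoxymethoxy)-3-(3-methylbut-2-en-1-yl)benzaldehyde F8. The labile aliphatic aldehyde is then formed last under neutral conditions (2,2,6,6-tetramethylpiperidin-1-oxyl (cat.), PhI(OAc)2, CH2Cl2) to give 17, whose solution goes straight into step 13.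

Step 10. Substitution at the hindered, hydrogen-bonded phenoxide may be slow, so that base-induced aldol closure of the product onto its formyl group or loss of the bromide by hydrolysis takes over. The fallback sets out from 12 (with 9) and returns at 15, and forms the O1–C2 bond without base. Diazo transfer to 12 (p-acetamidobenzenesulfonyl azide, DBU, MeCN) gives methyl 2-diazo-2-[2,5-bis(methoxymethoxy)phenyl]acetate F9. Slow addition of F9 to 9 and Rh2(OAc)4 (1 mol%) in CH2Cl2 should give 15 by carbenoid insertion into the phenol O–H bond, which is faster than addition to a trisubstituted alkene.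

**Further compounds**

F1 | step 13 | 2-(allyloxy)-5-methoxy-4,6-bis(methoxymethoxy)-3-(3-methylbut-2-en-1-yl)benzaldehyde | O=Cc1c(OCC=C)c(CC=C(C)C)c(OCOC)c(OC)c1OCOC
F2 | step 13 | 1-[2-(allyloxy)-5-methoxy-4,6-bis(methoxymethoxy)-3-(3-methylbut-2-en-1-yl)phenyl]ethan-1-ol (racemic) | CC(O)c1c(OCC=C)c(CC=C(C)C)c(OCOC)c(OC)c1OCOC
F3 | step 13 | 1-[2-(allyloxy)-5-methoxy-4,6-bis(methoxymethoxy)-3-(3-methylbut-2-en-1-yl)phenyl]ethan-1-one | CC(=O)c1c(OCC=C)c(CC=C(C)C)c(OCOC)c(OC)c1OCOC
F4 | step 13 | 2,5-bis(methoxymethoxy)benzaldehyde | O=Cc1cc(OCOC)ccc1OCOC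
F5 | step 13 | (E)-1-[2-(allyloxy)-5-methoxy-4,6-bis(methoxymethoxy)-3-(3-methylbut-2-en-1-yl)phenyl]-3-[2,5-bis(methoxymethoxy)phenyl]prop-2-en-1-one | O=C(/C=C/c1cc(OCOC)ccc1OCOC)c1c(OCC=C)c(CC=C(C)C)c(OCOC)c(OC)c1OCOC
F6 | step 13 | [2-(allyloxy)-5-methoxy-4,6-bis(methoxymethoxy)-3-(3-methylbut-2-en-1-yl)phenyl]{(2R,3S)-3-[2,5-bis(methoxymethoxy)phenyl]oxiran-2-yl}methanone | O=C([C@@H]1O[C@H]1c1cc(OCOC)ccc1OCOC)c1c(OCC=C)c(CC=C(C)C)c(OCOC)c(OC)c1OCOC
F7 | step 13 | {(2R,3S)-3-[2,5-bis(methoxymethoxy)phenyl]oxiran-2-yl}[2-hydroxy-5-methoxy-4,6-bis(methoxymethoxy)-3-(3-methylbut-2-en-1-yl)phenyl]methanone | O=C([C@@H]1O[C@H]1c1cc(OCOC)ccc1OCOC)c1c(O)c(CC=C(C)C)c(OCOC)c(OC)c1OCOC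
F8 | step 12 | 2-{1-[2,5-bis(methoxymethoxy)phenyl]-2-hydroxyethoxy}-5-methoxy-4,6-bis(methoxymethoxy)-3-(3-methylbut-2-en-1-yl)benzaldehyde (racemic) | OCC(Oc1c(C=O)c(OCOC)c(OC)c(OCOC)c1CC=C(C)C)c1cc(OCOC)ccc1OCOC
F9 | step 10 | methyl 2-diazo-2-[2,5-bis(methoxymethoxy)phenyl]acetate | COC(=O)C(=[N+]=[N-])c1cc(OCOC)ccc1OCOC
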